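**Retrosynthetic overview**
- The oxolane ring is the only ring made and it is closed last. Both C–O bonds are cut back to water and the (2S,3S)-configured 8,8′-linked bis(p-quinone methide), the intermediate of the natural pathway. Hydration of one methide and oxa-1,6-addition onto the other set C5 and C2 from the two methyl-bearing centres.
- The bis(quinone methide) is not made by phenol radical coupling. It comes from fourfold dehydrogenation (Ag2O) of the enantiopure (2R,3R)-dibenzylbutane bisphenol, so the absolute configuration is fixed before the cascade.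
- C3 and C4 come from catalyst-controlled asymmetric hydrogenation of the achiral (1E,3E)-1,4-diaryl-2,3-dimethylbutadiene. This diene is a tautomer of the bis(quinone methide), so hydrogenation followed by dehydrogenation amounts to an enantioselective tautomerisation.
- The diene is assembled in one operation by double Heck arylation of 2,3-dimethylbuta-1,3-diene with 4-bromo-2,6-dimethoxyphenol, without protecting groups.

Assumption: the sense of induction in step 2 is taken from the (E)-1,2-diphenylpropene precedent as I recall it (S ligand gives R centres) and is checked on 6 before step 3; the enantiomeric ligand is used if the correlation is reversed.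

**Step 1**
Reactants: 1 4-bromo-2,6-dimethoxyphenol (2.2 equiv); 2 2,3-dimethylbuta-1,3-diene (1.0 equiv)
Product: 4 4,4′-[(1E,3E)-2,3-dimethylbuta-1,3-diene-1,4-diyl]bis(2,6-dimethoxyphenol), via monoaryl diene 3 (not isolated)
Conditions: Pd(OAc)2 (5 mol %), P(o-tol)3 (12 mol %), NaHCO3 (3 equiv), DMA, 115 °C, sealed tube, argon
Reagents that add atoms: none
Why: Twofold Mizoroki–Heck arylation of a conjugated diene, in which each ArPdBr adds to a terminal CH2 and the η3-allylpalladium intermediate undergoes syn β-hydride elimination from the new benzylic CH2 to give the aryl-conjugated alkene with the aryl group cis to the smaller methyl (E), the second arylation occurring at the remaining free terminus of 3; NaHCO3 is too weak to deprotonate the phenol and no stereocentre is formed.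

**Step 2**
Reactants: 4 4,4′-[(1E,3E)-2,3-dimethylbuta-1,3-diene-1,4-diyl]bis(2,6-dimethoxyphenol)
Product: 6 4,4′-[(2R,3R)-2,3-dimethylbutane-1,4-diyl]bis(2,6-dimethoxyphenol), via monoene 5 (not isolated)
Conditions: H2 (50 bar), [Ir(cod)(L)][B(3,5-(CF3)2C6H3)4] (2 mol %; L = (S)-4-tert-butyl-2-[2-(di-o-tolylphosphanyl)phenyl]-4,5-dihydro-1,3-oxazole), CH2Cl2, 25 °C
Reagents that add atoms: none
Why: Iridium-catalysed asymmetric hydrogenation of unfunctionalised E-trisubstituted aryl alkenes (Pfaltz type), in which the N,P-ligated iridium dihydride adds H2 syn to the same enantioface of each ArCH=C(Me)– unit under catalyst control (R at each centre with the S ligand, by analogy with (E)-1,2-diphenylpropene), so that C2 and C3 are both set here and any wrong-face event ends up in the separable meso isomer, which raises the ee of the R,R product.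

**Step 3**
Reactants: 6 4,4′-[(2R,3R)-2,3-dimethylbutane-1,4-diyl]bis(2,6-dimethoxyphenol)
Product: 10 (2S,3S,4S,5R)-2,5-bis(4-hydroxy-3,5-dimethoxyphenyl)-3,4-dimethyloxolane, via mono(quinone methide) 7 (not isolated), via bis(quinone methide) 8 (not isolated), via hydroxy quinone methide 9 (not isolated)
Conditions: Ag2O (6 equiv), 4 Å MS, CH2Cl2 (0.01 M), 23 °C, dark, N2; filter; then THF/aq. KH2PO4 (pH 4.5) 3:1, 0 °C
Reagents that add atoms: water, O
Why: Proposed new method: Ag2O dehydrogenates each 4-alkyl-2,6-dimethoxyphenol unit to a p-quinone methide (closest known type: Ag2O oxidation of 4-alkyl-2,6-dimethoxyphenols to p-quinone methides that are used in solution), giving the same 8,8′-linked bis(quinone methide) that arises in the dehydrodimerisation of propenylphenols; water then adds 1,6 to one methide carbon in the conformer whose allylic H eclipses the exocyclic C=C (A(1,3)-strain control), on the face anti to the branched chain, which gives the R carbinol syn to its methyl neighbour (C5 cis to the C4 methyl), and this hydroxyl closes the ring by 5-exo oxa-1,6-addition to the second methide through the analogous H-in-plane conformer, placing that aryl group trans to the C3 methyl (C2 = S), the known biomimetic hydration and cyclisation of such bis(quinone methides) being the model for both C–O bond formations.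

**Compound list**
1 | 4-bromo-2,6-dimethoxyphenol | COc1cc(Br)cc(OC)c1O | starting material
2 | 2,3-dimethylbuta-1,3-diene | CC(=C)C(C)=C | starting material
3 | 4-[(1E)-2,3-dimethylbuta-1,3-dien-1-yl]-2,6-dimethoxyphenol | COc1cc(/C=C(C)/C(C)=C)cc(OC)c1O | intermediate (not isolated)
4 | 4,4′-[(1E,3E)-2,3-dimethylbuta-1,3-diene-1,4-diyl]bis(2,6-dimethoxyphenol) | COc1cc(/C=C(C)/C(C)=C/c2cc(OC)c(O)c(OC)c2)cc(OC)c1O | intermediate
5 | 4,4′-[(1E,3R)-2,3-dimethylbut-1-ene-1,4-diyl]bis(2,6-dimethoxyphenol) | COc1cc(/C=C(C)/[C@H](C)Cc2cc(OC)c(O)c(OC)c2)cc(OC)c1O | intermediate (not isolated)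
6 | 4,4′-[(2R,3R)-2,3-dimethylbutane-1,4-diyl]bis(2,6-dimethoxyphenol) | COc1cc(C[C@@H](C)[C@H](C)Cc2cc(OC)c(O)c(OC)c2)cc(OC)c1O | intermediate
7 | 4-[(2S,3R)-4-(4-hydroxy-3,5-dimethoxyphenyl)-2,3-dimethylbutylidene]-2,6-dimethoxycyclohexa-2,5-dien-1-one | COC1=CC(=C[C@@H](C)[C@H](C)Cc2cc(OC)c(O)c(OC)c2)C=C(OC)C1=O | intermediate (not isolated)
8 | 4,4′-[(2S,3S)-2,3-dimethylbutane-1,4-diylidene]bis(2,6-dimethoxycyclohexa-2,5-dien-1-one) | COC1=CC(=C[C@@H](C)[C@H](C)C=C2C=C(OC)C(=O)C(OC)=C2)C=C(OC)C1=O | intermediate (not isolated)
9 | 4-[(2R,3S,4R)-4-hydroxy-4-(4-hydroxy-3,5-dimethoxyphenyl)-2,3-dimethylbutylidene]-2,6-dimethoxycyclohexa-2,5-dien-1-one | COc1cc([C@H](O)[C@@H](C)[C@H](C)C=C2C=C(OC)C(=O)C(OC)=C2)cc(OC)c1O | intermediate (not isolated)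
10 | (2S,3S,4S,5R)-2,5-bis(4-hydroxy-3,5-dimethoxyphenyl)-3,4-dimethyloxolane (CNP0217414.2) | COc1cc([C@H]2O[C@@H](c3cc(OC)c(O)c(OC)c3)[C@@H](C)[C@@H]2C)cc(OC)c1O | target

**Totals**
Total step count: 3. Longest linear sequence: 3 steps (1 and 2 to 10).

**Steps most likely to fail, highest risk first**

Step 3. The second phenol may not be oxidised before the mono(quinone methide) 7 is consumed by arene attack (aryltetralin) or by intermolecular phenol addition. The methides may also tautomerise back to 4, which loses material but gives a recyclable achiral diene. The facial preference in the hydration is only moderate, so the all-trans C5 epimer is the expected by-product; it is removed by chromatography, and the acid is kept weak and cold because stronger acid equilibrates the product towards that epimer.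

The fallback sets out from 6 and comes back at 8. DDQ (2.2 equiv) in CH2Cl2/MeOH at 0 °C oxidises one benzylic position at a time, and methanol quenches each quinone methide as soon as it forms. This gives the storable bis(benzylic methyl ether) 4,4′-[(2S,3S)-1,4-dimethoxy-2,3-dimethylbutane-1,4-diyl]bis(2,6-dimethoxyphenol) F1, a mixture at C1 and C4 that does not matter. TMSBr in CH2Cl2 at 0 °C converts it into the bis(benzylic bromide) 4,4′-[(2S,3S)-1,4-dibromo-2,3-dimethylbutane-1,4-diyl]bis(2,6-dimethoxyphenol) F2. Brief shaking with cold aqueous NaHCO3 then eliminates HBr twice and releases 8 without any oxidant. The hydration is then run exactly as in the second stage of step 3.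

Step 2. The acidic iridium hydride may protonate the p-hydroxystyrene units and cause oligomerisation. The conjugated diene may bind η4 and slow turnover, and a mismatched second reduction would raise the meso content. The meso isomer is removed by crystallisation, or later as the cis-dimethyl oxolanes.

The fallback sets out from 4 and comes back at 6. Ac2O/pyridine gives the diacetate [(1E,3E)-2,3-dimethylbuta-1,3-diene-1,4-diyl]bis(2,6-dimethoxy-4,1-phenylene) diacetate F3, an ordinary aryl-substituted diene that can no longer form a quinone methide. The same iridium hydrogenation gives [(2R,3R)-2,3-dimethylbutane-1,4-diyl]bis(2,6-dimethoxy-4,1-phenylene) diacetate F4. Methanolysis with K2CO3 in MeOH at 0 °C returns 6.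

Step 1. Oxidative addition of the electron-rich bromophenol may be sluggish, the reaction may stop at 3, the allylpalladium intermediate may be trapped, and E/Z mixtures would need crystallisation.

The fallback sets out from 1 and comes back at 4, building the diene with defined geometry from an alkyne. Sonogashira coupling of 1 with propyne (PdCl2(PPh3)2, CuI, Et3N, DMF, 70 °C) gives 2,6-dimethoxy-4-(prop-1-yn-1-yl)phenol F5. Copper-catalysed syn-hydroboration (CuCl, Xantphos, NaOt-Bu, B2pin2, MeOH, THF) places boron on the methyl-bearing carbon and gives 2,6-dimethoxy-4-[(1Z)-2-(4,4,5,5-tetramethyl-1,3,2-dioxaborolan-2-yl)prop-1-en-1-yl]phenol F6. Palladium-catalysed oxidative homocoupling (Pd(OAc)2, K2CO3, O2, aqueous MeOH) joins two such units with retention of alkene geometry to give 4.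

**Further compounds**
F1 | step 3 | 4,4′-[(2S,3S)-1,4-dimethoxy-2,3-dimethylbutane-1,4-diyl]bis(2,6-dimethoxyphenol), mixture at C1 and C4 | COc1cc(C(OC)[C@@H](C)[C@H](C)C(OC)c2cc(OC)c(O)c(OC)c2)cc(OC)c1O
F2 | step 3 | 4,4′-[(2S,3S)-1,4-dibromo-2,3-dimethylbutane-1,4-diyl]bis(2,6-dimethoxyphenol), mixture at C1 and C4 | COc1cc(C(Br)[C@@H](C)[C@H](C)C(Br)c2cc(OC)c(O)c(OC)c2)cc(OC)c1O
F3 | step 2 | [(1E,3E)-2,3-dimethylbuta-1,3-diene-1,4-diyl]bis(2,6-dimethoxy-4,1-phenylene) diacetate | COc1cc(/C=C(C)/C(C)=C/c2cc(OC)c(OC(C)=O)c(OC)c2)cc(OC)c1OC(C)=O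
F4 | step 2 | [(2R,3R)-2,3-dimethylbutane-1,4-diyl]bis(2,6-dimethoxy-4,1-phenylene) diacetate | COc1cc(C[C@@H](C)[C@H](C)Cc2cc(OC)c(OC(C)=O)c(OC)c2)cc(OC)c1OC(C)=O
F5 | step 1 | 2,6-dimethoxy-4-(prop-1-yn-1-yl)phenol | COc1cc(C#CC)cc(OC)c1O
F6 | step 1 | 2,6-dimethoxy-4-[(1Z)-2-(4,4,5,5-tetramethyl-1,3,2-dioxaborolan-2-yl)prop-1-en-1-yl]phenol | COc1cc(/C=C(C)/B2OC(C)(C)C(C)(C)O2)cc(OC)c1O
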